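**Plan**

1. Oxocine numbering as in the target's name: O1, C2 (ethyl), C3 (Br), C4, C5=C6, C7, C8 (side chain); C1′ is the acetoxy carbon. Retrosynthesis first removes the acetate, the enyne (Colvin alkynylation, cross-metathesis), the allyl group at C1′ (chelation-controlled allylation) and exchanges Br for OH and then C=O, reaching oxocin-3-one 10.
2. 10 is cut at C4–C5 and at O1–C8 in one operation, back to enol acetal 8, a 4-methylidene-1,3-dioxolane made from (R)-2-hydroxybutanoic acid and a trans-cyclopropanecarbaldehyde.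
3. Enabling feature: with C3 as a ketone, C5 is β to the carbonyl (aldol-type retron for C4–C5) and O1 is homoallylic to C5=C6 along O1–C8–C7–C6=C5 (cyclopropylcarbinyl-to-homoallyl retron). C6, C7 and C8 can therefore be stored as a cyclopropane on the acetal carbon that becomes C5.
4. Forward order of rings: cyclopropane (step 2), dioxolanone and dioxolane (steps 4, 5), five-membered oxolan-3-one (in the flask), then the eight-membered oxocine by three-atom ring expansion (step 6). The side chain is grown afterwards from the hydroxymethyl arm on C8.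
5. Stereochemistry: C2 from (R)-2-hydroxybutanoic acid; C8 from the Charette cyclopropanation, transferred with inversion in step 6; C3 by hydride reduction then SN2 bromination; C1′ by Cram-chelate allylation; 5Z from the ring; 3′E from cross-metathesis.

Key step: step 6

Assumption: 7, 8 and 9 are written as the cis isomers at the acetal-derived carbon; the other epimer, if formed in step 4, gives the same 10 because this carbon becomes sp2 in step 6.

**Route**

Step 1
Reactants: 1 (E)-but-2-ene-1,4-diol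
Product: 2 (E)-4-[(tert-butyldiphenylsilyl)oxy]but-2-en-1-ol
Conditions: NaH (1.0 equiv), THF, 0 °C; t-BuPh2SiCl (1.0 equiv), 0 °C to rt
Reagents that add atoms: tert-butyl(chloro)diphenylsilane, CC(C)(C)[Si](Cl)(c1ccccc1)c1ccccc1
Why: Monosilylation of a symmetrical diol through its sparingly soluble monosodium alkoxide (Williamson-type O-silylation), with no stereocentre involved.

Step 2
Reactants: 2 (E)-4-[(tert-butyldiphenylsilyl)oxy]but-2-en-1-ol
Product: 3 [(1R,2R)-2-{[(tert-butyldiphenylsilyl)oxy]methyl}cyclopropyl]methanol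
Conditions: Et2Zn, CH2I2, DME, CH2Cl2, −10 °C; (4S,5S)-2-butyl-N,N,N′,N′-tetramethyl-1,3,2-dioxaborolane-4,5-dicarboxamide (1.2 equiv), −10 °C to rt; aq NH4Cl
Reagents that add atoms: bis(iodomethyl)zinc Zn(CH2I)2, IC[Zn]CI, made in the flask from diethylzinc, CC[Zn]CC, and diiodomethane, ICI
Why: Charette asymmetric Simmons–Smith cyclopropanation, in which the zinc alkoxide bound to the chiral dioxaborolane directs methylene delivery to one alkene face, the E alkene gives the trans cyclopropane, and the (4S,5S) ligand (the enantiomer of the one that turns cinnamyl alcohol into the (2S,3S) product) should give the (1R,2R) carbinol.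

Step 3
Reactants: 3 [(1R,2R)-2-{[(tert-butyldiphenylsilyl)oxy]methyl}cyclopropyl]methanol
Product: 4 (1R,2R)-2-{[(tert-butyldiphenylsilyl)oxy]methyl}cyclopropane-1-carbaldehyde
Conditions: Dess–Martin periodinane, CH2Cl2, 0 °C to rt
Reagents that add atoms: none
Why: Dess–Martin oxidation stops at the aldehyde under neutral conditions, so the trans cyclopropane (also the more stable isomer) is not epimerised.

Step 4
Reactants: 4 (1R,2R)-2-{[(tert-butyldiphenylsilyl)oxy]methyl}cyclopropane-1-carbaldehyde; 5 (R)-2-hydroxybutanoic acid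
Product: 7 (2R,5R)-2-[(1R,2R)-2-{[(tert-butyldiphenylsilyl)oxy]methyl}cyclopropyl]-5-ethyl-1,3-dioxolan-4-one, via bis(trimethylsilyl) hydroxybutanoate 6 (not isolated)
Conditions: 5, Me3SiCl (2.2 equiv), Et3N (2.3 equiv), CH2Cl2, 0 °C to rt, filter; then 4, Me3SiOTf (5 mol%), CH2Cl2, −78 to −30 °C
Reagents that add atoms: none
Why: Silyl-triflate-catalysed acetalisation of a bis-silylated α-hydroxy acid with an aldehyde (1,3-dioxolan-4-one synthesis) at low temperature leaves the acid stereocentre untouched, and the new acetal centre (mainly cis) is erased again in step 6.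

Step 5
Reactants: 7 (2R,5R)-2-[(1R,2R)-2-{[(tert-butyldiphenylsilyl)oxy]methyl}cyclopropyl]-5-ethyl-1,3-dioxolan-4-one
Product: 8 (2R,5R)-2-[(1R,2R)-2-{[(tert-butyldiphenylsilyl)oxy]methyl}cyclopropyl]-5-ethyl-4-methylidene-1,3-dioxolane
Conditions: Cp2TiMe2 (2.5 equiv), toluene, 65 °C, dark; filtration through basic alumina
Reagents that add atoms: dimethyltitanocene Cp2TiMe2, C[Ti](C)(C1C=CC=C1)C1C=CC=C1
Why: Petasis methylenation, in which Cp2Ti=CH2 formed thermally from Cp2TiMe2 converts the lactone carbonyl into the exocyclic enol ether without touching the acetal, the standard entry to Petasis–Ferrier substrates.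

Step 6
Reactants: 8 (2R,5R)-2-[(1R,2R)-2-{[(tert-butyldiphenylsilyl)oxy]methyl}cyclopropyl]-5-ethyl-4-methylidene-1,3-dioxolane
Product: 10 (2R,8R,5Z)-8-{[(tert-butyldiphenylsilyl)oxy]methyl}-2-ethyl-7,8-dihydro-2H-oxocin-3(4H)-one, via cyclopropyl oxolanone 9 (not isolated)
Conditions: Me3SiOTf (0.3 equiv), 2,6-di-tert-butyl-4-methylpyridine (0.3 equiv), CH2Cl2, −78 to 0 °C; Et3N then aq NaHCO3 at −78 °C
Reagents that add atoms: none
Why: Proposed new method: Me3SiOTf ionises the enol acetal at the bond between the acetal carbon and the enol-ether oxygen to a cyclopropyl-stabilised oxocarbenium ion tethered to a silyl enol ether, which recloses through carbon (the Petasis–Ferrier 1,3 O-to-C shift of 4-methylidene-1,3-dioxolanes, the known half and the closest known reaction type) to the 2,5-cis oxolan-3-one 9 and so forms the C4–C5 bond. The new half is a second ionisation: 9 is a β-alkoxy ketone with a cyclopropyl group on the alkoxy carbon, so the silyl Lewis acid can cleave its C5–O bond (retro-oxa-Michael through the silyl enol ether) to a cyclopropylcarbinyl cation, and the tethered oxygen re-adds at the substituted cyclopropane carbon with opening of its bond to C6 (cyclopropylcarbinyl-to-homoallyl opening, the reaction type of the Julia olefin synthesis, here with an internal oxygen nucleophile), a 1,4 oxygen shift that forms O1–C8, expands the ring by three atoms and, after kinetic protonation of the dienol at C4, leaves the β,γ-enone. Ring closures: the oxolanone by 5-(enolendo)-exo-trig attack of the enol ether on the oxocarbenium ion, the oxocine by endo-mode (homo-conjugate) opening of the cyclopropane in which all three cyclopropane carbons become ring members. Stereocontrol: C8 arises by backside attack with inversion at the cyclopropane carbon fixed in step 2; C2 is carried over from 5; the 5Z alkene is enforced because only the cisoid cation conformer lets the tethered oxygen reach the cyclopropane and an E alkene cannot sit in the eight-membered ring. Selectivity needed: opening at the substituted CH, not the CH2, of the cyclopropane (secured by better charge stabilisation at the secondary carbon and by the trans arrangement that leaves its backside free) and no capture of the cation by other nucleophiles (triflate is the only counter-ion, the base is a hindered pyridine, and the silyl ether oxygen sits trans across the cyclopropane, out of reach). The driving force is release of cyclopropane strain (about 27 kcal/mol) against the small strain of a cis-oxocene, so the reversible five-membered closure should drain into 10.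

Step 7
Reactants: 10 (2R,8R,5Z)-8-{[(tert-butyldiphenylsilyl)oxy]methyl}-2-ethyl-7,8-dihydro-2H-oxocin-3(4H)-one
Product: 11 (2R,3R,8R,5Z)-8-{[(tert-butyldiphenylsilyl)oxy]methyl}-2-ethyl-3,4,7,8-tetrahydro-2H-oxocin-3-ol
Conditions: LiBH(s-Bu)3, THF, −78 °C; then H2O
Reagents that add atoms: none
Why: Diastereoselective ketone reduction in which the bulky hydride should add from the face opposite the neighbouring C2 ethyl group (1,2-induction as with 2-alkylcycloalkanones), placing the hydroxyl cis to ethyl (3R).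

Step 8
Reactants: 11 (2R,3R,8R,5Z)-8-{[(tert-butyldiphenylsilyl)oxy]methyl}-2-ethyl-3,4,7,8-tetrahydro-2H-oxocin-3-ol
Product: 12 (2R,3S,8R,5Z)-3-bromo-8-{[(tert-butyldiphenylsilyl)oxy]methyl}-2-ethyl-3,4,7,8-tetrahydro-2H-oxocine
Conditions: CBr4, P(n-C8H17)3, toluene, 70 °C
Reagents that add atoms: tetrabromomethane, BrC(Br)(Br)Br
Why: Appel bromination, in which bromide displaces the alkoxyphosphonium group by SN2 and so inverts C3 to the 3S bromide trans to ethyl.

Step 9
Reactants: 12 (2R,3S,8R,5Z)-3-bromo-8-{[(tert-butyldiphenylsilyl)oxy]methyl}-2-ethyl-3,4,7,8-tetrahydro-2H-oxocine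
Product: 13 [(2R,7S,8R,4Z)-7-bromo-8-ethyl-3,6,7,8-tetrahydro-2H-oxocin-2-yl]methanol
Conditions: Bu4NF, AcOH, THF, 0 °C to rt
Reagents that add atoms: none
Why: Fluoride-mediated desilylation, buffered with acetic acid so that the secondary bromide is not eliminated.

Step 10
Reactants: 13 [(2R,7S,8R,4Z)-7-bromo-8-ethyl-3,6,7,8-tetrahydro-2H-oxocin-2-yl]methanol
Product: 14 (2R,7S,8R,4Z)-7-bromo-8-ethyl-3,6,7,8-tetrahydro-2H-oxocine-2-carbaldehyde
Conditions: Dess–Martin periodinane, CH2Cl2, 0 °C to rt; used crude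
Reagents that add atoms: none
Why: Dess–Martin oxidation gives the α-alkoxy aldehyde under non-basic conditions, which should avoid epimerisation at the ring carbon.

Step 11
Reactants: 14 (2R,7S,8R,4Z)-7-bromo-8-ethyl-3,6,7,8-tetrahydro-2H-oxocine-2-carbaldehyde
Product: 15 (1R)-1-[(2R,7S,8R,4Z)-7-bromo-8-ethyl-3,6,7,8-tetrahydro-2H-oxocin-2-yl]but-3-en-1-ol
Conditions: MgBr2·OEt2, CH2Cl2, −78 °C; CH2=CHCH2SnBu3, −78 to −20 °C; then H2O
Reagents that add atoms: allyltributylstannane, C=CC[Sn](CCCC)(CCCC)CCCC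
Why: Keck chelation-controlled allylation, in which MgBr2 bridges the aldehyde and ring oxygens and the stannane attacks the Cram chelate from the side of the ring-carbon hydrogen, which should set the carbinol carbon as R.

Step 12
Reactants: 15 (1R)-1-[(2R,7S,8R,4Z)-7-bromo-8-ethyl-3,6,7,8-tetrahydro-2H-oxocin-2-yl]but-3-en-1-ol
Product: 16 (2E,5R)-5-[(2R,7S,8R,4Z)-7-bromo-8-ethyl-3,6,7,8-tetrahydro-2H-oxocin-2-yl]-5-hydroxypent-2-enal
Conditions: (E)-crotonaldehyde (excess), second-generation Hoveyda–Grubbs catalyst (5 mol%), CH2Cl2, 40 °C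
Reagents that add atoms: (E)-crotonaldehyde, C/C=C/C=O
Why: Olefin cross-metathesis of the terminal alkene with crotonaldehyde gives the E enal under thermodynamic control, the internal cis alkene of the unstrained ring being far less reactive.

Step 13
Reactants: 16 (2E,5R)-5-[(2R,7S,8R,4Z)-7-bromo-8-ethyl-3,6,7,8-tetrahydro-2H-oxocin-2-yl]-5-hydroxypent-2-enal
Product: 17 (1R,3E)-1-[(2R,7S,8R,4Z)-7-bromo-8-ethyl-3,6,7,8-tetrahydro-2H-oxocin-2-yl]hex-3-en-5-yn-1-ol
Conditions: Me3SiCHN2, LiN(i-Pr)2 (excess for the free hydroxyl), THF, −78 to 0 °C; then H2O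
Reagents that add atoms: (trimethylsilyl)diazomethane, C[Si](C)(C)C=[N+]=[N-]
Why: Colvin homologation, in which lithiated trimethylsilyldiazomethane adds to the aldehyde, Peterson-type elimination gives a diazoalkene, and the alkylidene carbene rearranges by 1,2-hydrogen shift to the terminal alkyne with the E alkene retained.

Step 14
Reactants: 17 (1R,3E)-1-[(2R,7S,8R,4Z)-7-bromo-8-ethyl-3,6,7,8-tetrahydro-2H-oxocin-2-yl]hex-3-en-5-yn-1-ol
Product: 18 (1R,3E)-1-[(2R,7S,8R,4Z)-7-bromo-8-ethyl-3,6,7,8-tetrahydro-2H-oxocin-2-yl]hex-3-en-5-yn-1-yl acetate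
Conditions: Ac2O, pyridine, DMAP (cat.), CH2Cl2, 0 °C to rt
Reagents that add atoms: acetic anhydride, CC(=O)OC(C)=O
Why: DMAP-catalysed acetylation of the secondary alcohol, which touches no stereocentre.

**Compound list**

1 | (E)-but-2-ene-1,4-diol | OC/C=C/CO | starting material
2 | (E)-4-[(tert-butyldiphenylsilyl)oxy]but-2-en-1-ol | OC/C=C/CO[Si](c1ccccc1)(c1ccccc1)C(C)(C)C | intermediate
3 | [(1R,2R)-2-{[(tert-butyldiphenylsilyl)oxy]methyl}cyclopropyl]methanol | OC[C@@H]1C[C@H]1CO[Si](c1ccccc1)(c1ccccc1)C(C)(C)C | intermediate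
4 | (1R,2R)-2-{[(tert-butyldiphenylsilyl)oxy]methyl}cyclopropane-1-carbaldehyde | O=C[C@@H]1C[C@H]1CO[Si](c1ccccc1)(c1ccccc1)C(C)(C)C | intermediate
5 | (R)-2-hydroxybutanoic acid | CC[C@@H](O)C(=O)O | starting material
6 | trimethylsilyl (R)-2-[(trimethylsilyl)oxy]butanoate | CC[C@@H](O[Si](C)(C)C)C(=O)O[Si](C)(C)C | intermediate (not isolated)
7 | (2R,5R)-2-[(1R,2R)-2-{[(tert-butyldiphenylsilyl)oxy]methyl}cyclopropyl]-5-ethyl-1,3-dioxolan-4-one | CC[C@H]1O[C@@H]([C@@H]2C[C@H]2CO[Si](c3ccccc3)(c3ccccc3)C(C)(C)C)OC1=O | intermediate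
8 | (2R,5R)-2-[(1R,2R)-2-{[(tert-butyldiphenylsilyl)oxy]methyl}cyclopropyl]-5-ethyl-4-methylidene-1,3-dioxolane | CC[C@H]1O[C@@H]([C@@H]2C[C@H]2CO[Si](c3ccccc3)(c3ccccc3)C(C)(C)C)OC1=C | intermediate
9 | (2R,5R)-5-[(1R,2R)-2-{[(tert-butyldiphenylsilyl)oxy]methyl}cyclopropyl]-2-ethyloxolan-3-one | CC[C@H]1O[C@@H]([C@@H]2C[C@H]2CO[Si](c3ccccc3)(c3ccccc3)C(C)(C)C)CC1=O | intermediate (not isolated)
10 | (2R,8R,5Z)-8-{[(tert-butyldiphenylsilyl)oxy]methyl}-2-ethyl-7,8-dihydro-2H-oxocin-3(4H)-one | CC(C)(C)[Si](c1ccccc1)(c1ccccc1)OC[C@H]1C/C=C\CC(=O)[C@@H](CC)O1 | intermediate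
11 | (2R,3R,8R,5Z)-8-{[(tert-butyldiphenylsilyl)oxy]methyl}-2-ethyl-3,4,7,8-tetrahydro-2H-oxocin-3-ol | CC(C)(C)[Si](c1ccccc1)(c1ccccc1)OC[C@H]1C/C=C\C[C@@H](O)[C@@H](CC)O1 | intermediate
12 | (2R,3S,8R,5Z)-3-bromo-8-{[(tert-butyldiphenylsilyl)oxy]methyl}-2-ethyl-3,4,7,8-tetrahydro-2H-oxocine | CC(C)(C)[Si](c1ccccc1)(c1ccccc1)OC[C@H]1C/C=C\C[C@H](Br)[C@@H](CC)O1 | intermediate
13 | [(2R,7S,8R,4Z)-7-bromo-8-ethyl-3,6,7,8-tetrahydro-2H-oxocin-2-yl]methanol | OC[C@H]1C/C=C\C[C@H](Br)[C@@H](CC)O1 | intermediate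
14 | (2R,7S,8R,4Z)-7-bromo-8-ethyl-3,6,7,8-tetrahydro-2H-oxocine-2-carbaldehyde | O=C[C@H]1C/C=C\C[C@H](Br)[C@@H](CC)O1 | intermediate
15 | (1R)-1-[(2R,7S,8R,4Z)-7-bromo-8-ethyl-3,6,7,8-tetrahydro-2H-oxocin-2-yl]but-3-en-1-ol | C=CC[C@@H](O)[C@H]1C/C=C\C[C@H](Br)[C@@H](CC)O1 | intermediate
16 | (2E,5R)-5-[(2R,7S,8R,4Z)-7-bromo-8-ethyl-3,6,7,8-tetrahydro-2H-oxocin-2-yl]-5-hydroxypent-2-enal | O=C/C=C/C[C@@H](O)[C@H]1C/C=C\C[C@H](Br)[C@@H](CC)O1 | intermediate
17 | (1R,3E)-1-[(2R,7S,8R,4Z)-7-bromo-8-ethyl-3,6,7,8-tetrahydro-2H-oxocin-2-yl]hex-3-en-5-yn-1-ol | C#C/C=C/C[C@@H](O)[C@H]1C/C=C\C[C@H](Br)[C@@H](CC)O1 | intermediate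
18 | (1R,3E)-1-[(2R,7S,8R,4Z)-7-bromo-8-ethyl-3,6,7,8-tetrahydro-2H-oxocin-2-yl]hex-3-en-5-yn-1-yl acetate | C#C/C=C/C[C@@H](OC(C)=O)[C@H]1C/C=C\C[C@H](Br)[C@@H](CC)O1 | target

**Count**

Total steps: 14. Longest linear sequence: 14 steps (1 to 18); 5 enters in step 4.

**Steps most likely to fail**

1. Step 6 (Proposed new method). What may go wrong:
 - The second ionisation may not set in, so the sequence stops at oxolanone 9.
 - The cyclopropylcarbinyl cation may be opened at its CH2 carbon, be captured by triflate or lose a proton to a diene.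
 - C2 may epimerise through the silyl enol ether.
 - The alkene may move into conjugation with the ketone.

 Fallback (known chemistry, ring closure moved to the C5=C6 bond); it sets out from 5 and comes back at 10. 5 is coupled with MeNH(OMe)·HCl (EDC·HCl, HOBt, i-Pr2NEt) to (2R)-2-hydroxy-N-methoxy-N-methylbutanamide F1. Its sodium alkoxide (NaH, THF) is alkylated with bromoacetic acid (Williamson etherification) to {[(2R)-1-[methoxy(methyl)amino]-1-oxobutan-2-yl]oxy}acetic acid F2. The mixed pivalic anhydride (t-BuCOCl, Et3N) acylates lithiated (S)-4-benzyl-1,3-oxazolidin-2-one to give (4S)-4-benzyl-3-[({(2R)-1-[methoxy(methyl)amino]-1-oxobutan-2-yl}oxy)acetyl]-1,3-oxazolidin-2-one F3. The sodium enolate (NaN(SiMe3)2, THF, −78 °C) is alkylated with allyl iodide anti to the benzyl group (Evans-type glycolate alkylation), which sets C8 in (4S)-4-benzyl-3-[(2R)-2-({(2R)-1-[methoxy(methyl)amino]-1-oxobutan-2-yl}oxy)pent-4-enoyl]-1,3-oxazolidin-2-one F4. NaBH4 in THF/H2O removes the auxiliary reductively and leaves the Weinreb amide, giving (2R)-2-{[(2R)-1-hydroxypent-4-en-2-yl]oxy}-N-methoxy-N-methylbutanamide F5. t-BuPh2SiCl and imidazole give (2R)-2-{[(2R)-1-[(tert-butyldiphenylsilyl)oxy]pent-4-en-2-yl]oxy}-N-methoxy-N-methylbutanamide F6. CH2=CHCH2MgBr (THF, −78 °C, Weinreb ketone synthesis) gives (5R)-5-{[(2R)-1-[(tert-butyldiphenylsilyl)oxy]pent-4-en-2-yl]oxy}hept-1-en-4-one F7. Ring-closing metathesis (second-generation Grubbs catalyst, CH2Cl2, high dilution, 40 °C) then closes the eight-membered ring and gives 10.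

2. Step 7. What may go wrong: hydride delivery from the wrong face, because the flexible eight-membered ring may not shield the face next to the ethyl group, or base-induced migration of the alkene into conjugation before reduction. Fallback (the stereocentre is corrected by SN2 inversion, not set by face selection); it sets out from 10 and comes back at 11. 10 is reduced under Luche conditions (NaBH4, CeCl3·7H2O, MeOH, −40 °C), which are non-basic. The trans alcohol (2R,3S,8R,5Z)-8-{[(tert-butyldiphenylsilyl)oxy]methyl}-2-ethyl-3,4,7,8-tetrahydro-2H-oxocin-3-ol F8 is inverted by Mitsunobu reaction (4-nitrobenzoic acid, PPh3, DIAD) to (2R,3R,8R,5Z)-8-{[(tert-butyldiphenylsilyl)oxy]methyl}-2-ethyl-3,4,7,8-tetrahydro-2H-oxocin-3-yl 4-nitrobenzoate F9. Methanolysis (K2CO3, MeOH) gives 11.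

3. Step 8. What may go wrong: ionisation of the activated alcohol with participation of the ring oxygen (retention or ring contraction), or elimination towards the ring alkene, in place of clean inversion. Fallback (a discrete sulfonate and an external bromide source in place of in-flask phosphonium activation); it sets out from 11 and comes back at 12. 11 is converted with ClCH2SO2Cl and 2,6-lutidine (CH2Cl2, 0 °C) into (2R,3R,8R,5Z)-8-{[(tert-butyldiphenylsilyl)oxy]methyl}-2-ethyl-3,4,7,8-tetrahydro-2H-oxocin-3-yl chloromethanesulfonate F10. Bu4NBr (toluene, 60 °C) displaces the sulfonate by SN2 with inversion to give 12.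

**Further compounds**

F1 | step 6 | (2R)-2-hydroxy-N-methoxy-N-methylbutanamide | CC[C@@H](O)C(=O)N(C)OC
F2 | step 6 | {[(2R)-1-[methoxy(methyl)amino]-1-oxobutan-2-yl]oxy}acetic acid | CC[C@@H](OCC(=O)O)C(=O)N(C)OC
F3 | step 6 | (4S)-4-benzyl-3-[({(2R)-1-[methoxy(methyl)amino]-1-oxobutan-2-yl}oxy)acetyl]-1,3-oxazolidin-2-one | CC[C@@H](OCC(=O)N1[C@@H](Cc2ccccc2)COC1=O)C(=O)N(C)OC
F4 | step 6 | (4S)-4-benzyl-3-[(2R)-2-({(2R)-1-[methoxy(methyl)amino]-1-oxobutan-2-yl}oxy)pent-4-enoyl]-1,3-oxazolidin-2-one | CC[C@@H](O[C@H](CC=C)C(=O)N1[C@@H](Cc2ccccc2)COC1=O)C(=O)N(C)OC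
F5 | step 6 | (2R)-2-{[(2R)-1-hydroxypent-4-en-2-yl]oxy}-N-methoxy-N-methylbutanamide | CC[C@@H](O[C@H](CC=C)CO)C(=O)N(C)OC
F6 | step 6 | (2R)-2-{[(2R)-1-[(tert-butyldiphenylsilyl)oxy]pent-4-en-2-yl]oxy}-N-methoxy-N-methylbutanamide | CC[C@@H](O[C@H](CC=C)CO[Si](c1ccccc1)(c1ccccc1)C(C)(C)C)C(=O)N(C)OC
F7 | step 6 | (5R)-5-{[(2R)-1-[(tert-butyldiphenylsilyl)oxy]pent-4-en-2-yl]oxy}hept-1-en-4-one | CC[C@@H](O[C@H](CC=C)CO[Si](c1ccccc1)(c1ccccc1)C(C)(C)C)C(=O)CC=C
F8 | step 7 | (2R,3S,8R,5Z)-8-{[(tert-butyldiphenylsilyl)oxy]methyl}-2-ethyl-3,4,7,8-tetrahydro-2H-oxocin-3-ol | CC(C)(C)[Si](c1ccccc1)(c1ccccc1)OC[C@H]1C/C=C\C[C@H](O)[C@@H](CC)O1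
F9 | step 7 | (2R,3R,8R,5Z)-8-{[(tert-butyldiphenylsilyl)oxy]methyl}-2-ethyl-3,4,7,8-tetrahydro-2H-oxocin-3-yl 4-nitrobenzoate | CC(C)(C)[Si](c1ccccc1)(c1ccccc1)OC[C@H]1C/C=C\C[C@@H](OC(=O)c2ccc(cc2)[N+](=O)[O-])[C@@H](CC)O1
F10 | step 8 | (2R,3R,8R,5Z)-8-{[(tert-butyldiphenylsilyl)oxy]methyl}-2-ethyl-3,4,7,8-tetrahydro-2H-oxocin-3-yl chloromethanesulfonate | CC(C)(C)[Si](c1ccccc1)(c1ccccc1)OC[C@H]1C/C=C\C[C@@H](OS(=O)(=O)CCl)[C@@H](CC)O1
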